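The target is an erythro 8-O-4' neolignan whose central carbon C8 is bonded to three different partners: the ether oxygen of ring B, the benzylic carbinol C7 on ring A and the hydroxymethyl carbon C9. The plan lets one diazoacetate carbon acquire all three in a single dirhodium/zirconium co-catalysed event: the ring B phenol adds to the carbenoid and the oxonium ylide is intercepted by the ring A aldehyde, forming the C8–O and C7–C8 bonds and both stereocentres (7R,8S in the target) with C9 at the ester level. The precursors are a vanillin-derived aldehyde carrying the glycerol ether as its acetonide, a silyl-protected syringyl propanol and ethyl diazoacetate; ester reduction and one mild acidic deprotection follow.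

Key step: step 4

Assumption: C7 is the benzylic carbinol carbon on ring A, C8 the aryloxy-bearing carbon and C9 the hydroxymethyl carbon; the enantiomer of BINOL is chosen to deliver the (7R,8S) erythro series, and the sense is checked in a first run.

Step 1
Reactants: 1 vanillin; 2 2,2-dimethyl-1,3-dioxan-5-ol
Product: 3 4-[(2,2-dimethyl-1,3-dioxan-5-yl)oxy]-3-methoxybenzaldehyde
Conditions: PPh3, DIAD, THF, 0 °C → 50 °C
Reagents that add atoms: none
Why: Mitsunobu etherification, in which the acidic phenol of vanillin displaces the activated secondary carbinol of the symmetric dioxanol (no stereocentre is involved) while the aldehyde is inert to the reagents.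

Step 2
Reactants: 4 4-allyl-2,6-dimethoxyphenol
Product: 6 4-(3-hydroxypropyl)-2,6-dimethoxyphenol, via B-alkyl-9-BBN adduct 5 (not isolated)
Conditions: 9-BBN (2.5 equiv), THF, 0 °C → rt; then aq. NaOH, 30% H2O2, 0 °C → rt
Reagents that add atoms: hydrogen peroxide, OO
Why: Anti-Markovnikov hydroboration–oxidation, in which the bulky borane places boron on the terminal allyl carbon (the excess absorbs the phenolic proton) and cold alkaline peroxide converts the C–B bond into the primary alcohol.

Step 3
Reactants: 6 4-(3-hydroxypropyl)-2,6-dimethoxyphenol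
Product: 7 4-[3-(tert-butyldimethylsilyloxy)propyl]-2,6-dimethoxyphenol
Conditions: TBSCl (1.05 equiv), imidazole, CH2Cl2, 0 °C
Reagents that add atoms: tert-butyldimethylsilyl chloride, CC(C)(C)[Si](C)(C)Cl
Why: Chemoselective silyl ether formation, since with a weak base the unhindered primary alcohol should be silylated much faster than the undeprotonated phenol flanked by two methoxy groups.

Step 4
Reactants: 3 4-[(2,2-dimethyl-1,3-dioxan-5-yl)oxy]-3-methoxybenzaldehyde; 7 4-[3-(tert-butyldimethylsilyloxy)propyl]-2,6-dimethoxyphenol; 8 ethyl diazoacetate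
Product: 10 ethyl (2R,3R)-2-{4-[3-(tert-butyldimethylsilyloxy)propyl]-2,6-dimethoxyphenoxy}-3-{4-[(2,2-dimethyl-1,3-dioxan-5-yl)oxy]-3-methoxyphenyl}-3-hydroxypropanoate (erythro), via oxonium ylide 9 (not isolated)
Conditions: Rh2(OAc)4 (2 mol %), preformed Zr(OBu)4/BINOL (1:2, 20 mol %, butanol removed in vacuo; ligand enantiomer chosen for 10), 4 Å MS, CH2Cl2, 0 °C; 3 (1.5 equiv); 8 (1.5 equiv) added over 4 h by syringe pump
Reagents that add atoms: none
Why: Proposed new method: Rh2(OAc)4 should expel N2 from 8 to give a catalyst-bound carbenoid whose unhindered carbon is attacked by the phenolic oxygen of 7, and the resulting oxonium ylide 9 (a rhodium-associated enol) should add through C8 to the aldehyde of 3 held on the zirconium binaphtholate before its O–H proton migrates to carbon, so that the C8–O and C7–C8 bonds form in one event and no ring is closed. The closest known reaction type is the Rh2(OAc)4-catalysed three-component aldol-type coupling of aryldiazoacetates, alcohols and aldehydes with a chiral zirconium–BINOL Lewis acid; an acceptor-only diazoacetate, a phenol and an electron-rich aldehyde lie outside its proven scope. Both stereocentres arise in the C–C bond formation: the erythro relationship is expected from a hydrogen-bonded, closed transition state in which the oxonium O–H points at the zirconium-bound carbonyl oxygen and ring A lies anti to the bulky 2,6-dimethoxyaryloxy group, and the absolute sense (7R) from the aldehyde face left open by the chosen BINOL enantiomer on tetravalent zirconium. The step needs trapping to outrun the 1,2-proton shift, which the crowded oxygen of the 2,6-dimethoxyphenol (slow proton transfer) and Lewis-acid activation of the aldehyde should favour, and it needs the phenol to be the only O–H donor, which the silyl ether, the acetonide and the removal of butanol from the catalyst secure. Slow addition of 8 keeps its concentration low and so suppresses carbene dimerisation and direct Lewis-acid-promoted addition of the diazo ester to the aldehyde.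

Step 5
Reactants: 10 ethyl (2R,3R)-2-{4-[3-(tert-butyldimethylsilyloxy)propyl]-2,6-dimethoxyphenoxy}-3-{4-[(2,2-dimethyl-1,3-dioxan-5-yl)oxy]-3-methoxyphenyl}-3-hydroxypropanoate
Product: 11 (1R,2S)-2-{4-[3-(tert-butyldimethylsilyloxy)propyl]-2,6-dimethoxyphenoxy}-1-{4-[(2,2-dimethyl-1,3-dioxan-5-yl)oxy]-3-methoxyphenyl}propane-1,3-diol
Conditions: LiBH4, THF, 0 °C → rt
Reagents that add atoms: none
Why: Ester reduction with LiBH4, which should convert the activated α-aryloxy ester into the C9 primary alcohol without touching the silyl ether, the acetonide or the aryl ethers, and is not basic enough in the cold to cause retro-aldol cleavage or epimerisation at C8 (the C8 descriptor changes from R to S only through the priority rules).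

Step 6
Reactants: 11 (1R,2S)-2-{4-[3-(tert-butyldimethylsilyloxy)propyl]-2,6-dimethoxyphenoxy}-1-{4-[(2,2-dimethyl-1,3-dioxan-5-yl)oxy]-3-methoxyphenyl}propane-1,3-diol
Product: 12 (1R,2S)-1-{4-[(1,3-dihydroxypropan-2-yl)oxy]-3-methoxyphenyl}-2-[4-(3-hydroxypropyl)-2,6-dimethoxyphenoxy]propane-1,3-diol (erythro, 7R,8S)
Conditions: AcOH/THF/H2O (3:1:1), 40 °C
Reagents that add atoms: none
Why: Acid-catalysed hydrolysis as a global deprotection, in which aqueous acetic acid should cleave the primary silyl ether and the isopropylidene acetal in the same medium while being too weak and too aqueous to ionise the benzylic C7 carbinol, so both stereocentres persist.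

Compound list
1 | vanillin (4-hydroxy-3-methoxybenzaldehyde) | COc1cc(C=O)ccc1O | starting material
2 | 2,2-dimethyl-1,3-dioxan-5-ol | CC1(C)OCC(O)CO1 | starting material
3 | 4-[(2,2-dimethyl-1,3-dioxan-5-yl)oxy]-3-methoxybenzaldehyde (ring A aldehyde) | COc1cc(C=O)ccc1OC1COC(C)(C)OC1 | intermediate
4 | 4-allyl-2,6-dimethoxyphenol | COc1cc(CC=C)cc(OC)c1O | starting material
5 | 4-[3-(9-borabicyclo[3.3.1]nonan-9-yl)propyl]-2,6-dimethoxyphenol (B-alkyl-9-BBN adduct, not isolated) | COc1cc(CCCB2C3CCCC2CCC3)cc(OC)c1O | intermediate
6 | 4-(3-hydroxypropyl)-2,6-dimethoxyphenol | COc1cc(CCCO)cc(OC)c1O | intermediate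
7 | 4-[3-(tert-butyldimethylsilyloxy)propyl]-2,6-dimethoxyphenol (ring B phenol) | COc1cc(CCCO[Si](C)(C)C(C)(C)C)cc(OC)c1O | intermediate
8 | ethyl diazoacetate | CCOC(=O)C=[N+]=[N-] | starting material
9 | protic oxonium ylide from 7 and the ethoxycarbonyl carbene (rhodium-associated enol, not isolated) | CCOC(=O)[CH-][OH+]c1c(OC)cc(CCCO[Si](C)(C)C(C)(C)C)cc1OC | intermediate
10 | ethyl (2R,3R)-2-{4-[3-(tert-butyldimethylsilyloxy)propyl]-2,6-dimethoxyphenoxy}-3-{4-[(2,2-dimethyl-1,3-dioxan-5-yl)oxy]-3-methoxyphenyl}-3-hydroxypropanoate (erythro) | COc1cc([C@@H](O)[C@H](C(=O)OCC)Oc2c(OC)cc(CCCO[Si](C)(C)C(C)(C)C)cc2OC)ccc1OC1COC(C)(C)OC1 | intermediate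
11 | (1R,2S)-2-{4-[3-(tert-butyldimethylsilyloxy)propyl]-2,6-dimethoxyphenoxy}-1-{4-[(2,2-dimethyl-1,3-dioxan-5-yl)oxy]-3-methoxyphenyl}propane-1,3-diol | COc1cc([C@@H](O)[C@H](CO)Oc2c(OC)cc(CCCO[Si](C)(C)C(C)(C)C)cc2OC)ccc1OC1COC(C)(C)OC1 | intermediate
12 | (1R,2S)-1-{4-[(1,3-dihydroxypropan-2-yl)oxy]-3-methoxyphenyl}-2-[4-(3-hydroxypropyl)-2,6-dimethoxyphenoxy]propane-1,3-diol (erythro, 7R,8S) | COc1cc([C@@H](O)[C@H](CO)Oc2c(OC)cc(CCCO)cc2OC)ccc1OC(CO)CO | target

Total step count: 6
Longest linear sequence: 5 steps (4 → 6 → 7 → 10 → 11 → 12)

Steps most likely to fail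

1. Step 4. Proton transfer within the oxonium ylide may outrun its addition to the deactivated aldehyde, so that plain O–H insertion dominates, or the addition may proceed with poor erythro and facial selectivity. The fallback is a stepwise aldol with resolution in place of catalyst control, all known chemistry. Setting out from 7, Williamson alkylation with ethyl bromoacetate (K2CO3, acetone, reflux) should give ethyl {4-[3-(tert-butyldimethylsilyloxy)propyl]-2,6-dimethoxyphenoxy}acetate F1, which is also the O–H insertion by-product of step 4 and can be collected from unsuccessful runs. Its lithium enolate (LiN(iPr)2, THF, −78 °C) is added to aldehyde 3 and quenched cold with acetic acid. Lithium aryloxyacetate enolates are expected to favour the erythro aldol pair, which is purified on silica as the racemate of 10 and the mirror-image (2S,3S) ester F2. Preparative HPLC on a chiral stationary phase (amylose tris(3,5-dimethylphenylcarbamate)) removes F2 and brings the route back to 10 for step 5.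

2. Step 1. Displacement at the secondary carbinol flanked by two C–O bonds may be slow, with the activated alcohol diverted to elimination or to alkylation of the reduced azodicarboxylate. The fallback forms the aryl–oxygen bond instead of the alkyl–oxygen bond. Setting out from 2, NaH in DMF at 0 °C gives sodium 2,2-dimethyl-1,3-dioxan-5-olate F3, which should displace fluoride from commercial 4-fluoro-3-methoxybenzaldehyde (COc1cc(C=O)ccc1F) by nucleophilic aromatic substitution activated by the para formyl group (rt → 50 °C), returning directly to 3.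

3. Step 6. The primary silyl ether may hydrolyse slowly under acid mild enough for the benzylic carbinol, and prolonged exposure would allow ionisation at C7 with epimerisation to the threo series or capture by acetic acid. The fallback is an orthogonal, stepwise deprotection. Setting out from 11, fluoride cleavage of the silyl ether (Bu4NF buffered with AcOH, THF, rt) should give (1R,2S)-1-{4-[(2,2-dimethyl-1,3-dioxan-5-yl)oxy]-3-methoxyphenyl}-2-[4-(3-hydroxypropyl)-2,6-dimethoxyphenoxy]propane-1,3-diol F4. The remaining isopropylidene acetal is then hydrolysed alone by brief treatment with 80% aqueous AcOH at rt, returning at target 12.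

Further compounds
F1 | step 4 | ethyl {4-[3-(tert-butyldimethylsilyloxy)propyl]-2,6-dimethoxyphenoxy}acetate | CCOC(=O)COc1c(OC)cc(CCCO[Si](C)(C)C(C)(C)C)cc1OC
F2 | step 4 | ethyl (2S,3S)-2-{4-[3-(tert-butyldimethylsilyloxy)propyl]-2,6-dimethoxyphenoxy}-3-{4-[(2,2-dimethyl-1,3-dioxan-5-yl)oxy]-3-methoxyphenyl}-3-hydroxypropanoate (enantiomer of 10) | COc1cc([C@H](O)[C@@H](C(=O)OCC)Oc2c(OC)cc(CCCO[Si](C)(C)C(C)(C)C)cc2OC)ccc1OC1COC(C)(C)OC1
F3 | step 1 | sodium 2,2-dimethyl-1,3-dioxan-5-olate | CC1(C)OCC([O-])CO1.[Na+]
F4 | step 6 | (1R,2S)-1-{4-[(2,2-dimethyl-1,3-dioxan-5-yl)oxy]-3-methoxyphenyl}-2-[4-(3-hydroxypropyl)-2,6-dimethoxyphenoxy]propane-1,3-diol | COc1cc([C@@H](O)[C@H](CO)Oc2c(OC)cc(CCCO)cc2OC)ccc1OC1COC(C)(C)OC1
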